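**Plan**

1. Retrosynthetic cuts, in order: C6′=C7′ (ring-closing metathesis, ring B); O2–C3 and C3–C3a (cyclisation of an enynoic acid, Sonogashira coupling); C1′–C7a′ together with O2′–C3′ (CO2 bridged between an enolisable C7a′ and a C3′ epoxy sulfone); C3a–C7a (Dieckmann, ring A); C3′–C8′ (Darzens); the four bonds from the five-membered carbocycle to its side chains (two conjugate-addition/α-alkylation pairs).
2. Forward: (S)-4-silyloxycyclopentenone → all-trans tetrasubstituted cyclopentanone (the future carbocycle C6–C7–C7a′–C3a′–C3′) → spiro epoxy sulfone → ring A → bridging γ-lactone (key step) → butylidene butenolide → ring B.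
3. Enabling feature: C7a′ and C3′ are 1,3-related on the five-membered carbocycle. C7a′ carries C7′, kept as CHO so that C7a′ is enolisable. C3′ carries the acyl carbon C8′, so C3′/C8′ can be masked as an epoxy sulfone (α-keto cation equivalent). O–C(=O) from CO2 then spans C7a′ and C3′ as the two-atom bridge of a 2-oxabicyclo[2.2.1]heptan-3-one.
4. Stereochemistry: the C7 silyloxy centre of the starting enone directs the first conjugate addition and is then eliminated. Every later ring substituent enters trans to its neighbour (C7a′/C3a′, C7/C7a′, C6/C7 all trans; C6 and C3a′ are epimerisable towards this array). C7a′ and C3′ are fixed in the key step, which should funnel aldehyde epimers and epoxide diastereomers into one lactone. The Z alkene comes from anti addition across the alkyne.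

Key step: step 10

Remark: locants C1–C11 and C1′–C11′ follow phthalide numbering of the two C12 units of the target; "up/down" are the faces of the carbocycle drawn with C6→C7→C7a′→C3a′→C3′ clockwise; 1-tert-butoxy-1-(tert-butyldimethylsilyloxy)ethene and (S)-4-(tert-butyldimethylsilyloxy)cyclopent-2-en-1-one are taken as purchasable.

**Step 1**
Reactants: 1 (S)-4-(tert-butyldimethylsilyloxy)cyclopent-2-en-1-one; 2 1,3-dithiane; 3 4-iodobut-1-ene
Product: 6 (2S,3S,4S)-2-(but-3-en-1-yl)-4-(tert-butyldimethylsilyloxy)-3-(1,3-dithian-2-yl)cyclopentan-1-one, via 2-lithio-1,3-dithiane 4 (not isolated), via lithium enolate 5 (not isolated)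
Conditions: n-BuLi, THF, −30 °C; HMPA, then 1, −78 °C; then 3, −78 → −30 °C
Reagents that add atoms: none
Why: Tandem conjugate addition/enolate alkylation (three-component coupling): the lithiated dithiane, made 1,4-selective by HMPA, should add anti to the C7 silyloxy group (sets C7a′, dithianyl up), and the enolate should be alkylated anti to the new dithianyl group (sets C3a′, butenyl down).

**Step 2**
Reactants: 6 (2S,3S,4S)-2-(but-3-en-1-yl)-4-(tert-butyldimethylsilyloxy)-3-(1,3-dithian-2-yl)cyclopentan-1-one
Product: 7 (4R,5S)-5-(but-3-en-1-yl)-4-(1,3-dithian-2-yl)cyclopent-2-en-1-one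
Conditions: DBU, CH2Cl2, 0 °C
Reagents that add atoms: none
Why: E1cB β-elimination of silanolate from the β-silyloxy ketone should give the C6=C7 enone, with the two remaining stereocentres untouched under brief, cold base treatment.

**Step 3**
Reactants: 7 (4R,5S)-5-(but-3-en-1-yl)-4-(1,3-dithian-2-yl)cyclopent-2-en-1-one; 8 1-tert-butoxy-1-(tert-butyldimethylsilyloxy)ethene
Product: 9 tert-butyl 2-[4-(but-3-en-1-yl)-3-(tert-butyldimethylsilyloxy)-5-(1,3-dithian-2-yl)cyclopent-2-en-1-yl]acetate (1,5-trans; 4,5-trans)
Conditions: LiClO4 (10 mol%), CH2Cl2, 23 °C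
Reagents that add atoms: none
Why: Mukaiyama–Michael addition of the ketene silyl acetal to C7 anti to the adjacent dithianyl group (sets C7, acetate chain down), with silyl transfer giving the silyl enol ether regiodefined towards C6.

**Step 4**
Reactants: 9 tert-butyl 2-[4-(but-3-en-1-yl)-3-(tert-butyldimethylsilyloxy)-5-(1,3-dithian-2-yl)cyclopent-2-en-1-yl]acetate; 10 methyl acrylate
Product: 11 methyl 3-[3-(but-3-en-1-yl)-5-(2-tert-butoxy-2-oxoethyl)-4-(1,3-dithian-2-yl)-2-oxocyclopentyl]propanoate (all-trans: C6 chain up; C7 chain down; C7a′ dithianyl up; C3a′ butenyl down)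
Conditions: Bu4N[Ph3SiF2], THF, −78 → −40 °C; aq. NH4Cl
Reagents that add atoms: none
Why: Fluoride unmasks the C6 enolate regiospecifically and Michael addition to the acrylate should occur trans to the C7 chain (sets C6); C6 and C3a′ are epimerisable and the all-trans array is the thermodynamic one.

**Step 5**
Reactants: 12 chloromethyl phenyl sulfone; 13 1-iodopropane
Product: 14 (1-chlorobutyl) phenyl sulfone (racemic)
Conditions: NaOH (50% aq.), Bu4NBr (cat.), toluene, 23 °C
Reagents that add atoms: none
Why: Phase-transfer C-alkylation of the α-chloro sulfonyl carbanion, a standard entry to 1-chloroalkyl sulfones; the stereocentre is irrelevant because it is destroyed in step 10.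

**Step 6**
Reactants: 11 methyl 3-[3-(but-3-en-1-yl)-5-(2-tert-butoxy-2-oxoethyl)-4-(1,3-dithian-2-yl)-2-oxocyclopentyl]propanoate; 14 (1-chlorobutyl) phenyl sulfone
Product: 16 methyl 3-[7-(but-3-en-1-yl)-5-(2-tert-butoxy-2-oxoethyl)-6-(1,3-dithian-2-yl)-2-(phenylsulfonyl)-2-propyl-1-oxaspiro[2.4]heptan-4-yl]propanoate (ring substituents as in 11; diastereomer mixture at both epoxide carbons), via α-lithio sulfone 15 (not isolated)
Conditions: LiN(i-Pr)2, THF, −78 °C; add 11; −78 → 0 °C
Reagents that add atoms: none
Why: Darzens condensation of the α-chloro sulfonyl carbanion with the ketone (addition to C3′, then 3-exo-tet closure) should be chemoselective for the ketone over the esters; C3′ and C8′ are formed without control, which is acceptable because step 10 is stereoconvergent.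

**Step 7**
Reactants: 16 spiro epoxy sulfone diester
Product: 18 tert-butyl 2-(but-3-en-1-yl)-3-(1,3-dithian-2-yl)-3′-(phenylsulfonyl)-3′-propyl-5-(trifluoromethylsulfonyloxy)-2,3,3a,6,7,7a-hexahydrospiro[indene-1,2′-oxirane]-4-carboxylate (ring A trans-fused: H-6 down; H-7 up; C7a′ dithianyl up; C3a′ butenyl down), via lithium β-keto ester enolate 17 (not isolated)
Conditions: LiN(SiMe3)2 (2.2 equiv), THF, −78 → 0 °C; then PhN(SO2CF3)2, 0 → 23 °C
Reagents that add atoms: N-phenylbis(trifluoromethanesulfonimide), O=S(=O)(N(c1ccccc1)S(=O)(=O)C(F)(F)F)C(F)(F)F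
Why: Dieckmann condensation in which the tert-butyl acetate enolate (C7a) attacks the methyl ester (C3a), the tert-butyl ester being too hindered to serve as electrophile, closes ring A on the already trans C6/C7 chains without creating a stereocentre, and the enolate is trapped in situ as the enol triflate.

**Step 8**
Reactants: 18 enol triflate; 19 pent-1-yne
Product: 20 tert-butyl 2-(but-3-en-1-yl)-3-(1,3-dithian-2-yl)-5-(pent-1-yn-1-yl)-3′-(phenylsulfonyl)-3′-propyl-2,3,3a,6,7,7a-hexahydrospiro[indene-1,2′-oxirane]-4-carboxylate (stereochemistry as in 18)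
Conditions: PdCl2(PPh3)2 (5 mol%), CuI (10 mol%), Et3N, THF, 40 °C
Reagents that add atoms: none
Why: Sonogashira coupling of a β-triflyloxy enoate with a terminal alkyne is routine and places the alkyne cis to the ester on the ring-A double bond; no stereocentre is affected.

**Step 9**
Reactants: 20 enyne ester dithiane
Product: 21 tert-butyl 2-(but-3-en-1-yl)-3-formyl-5-(pent-1-yn-1-yl)-3′-(phenylsulfonyl)-3′-propyl-2,3,3a,6,7,7a-hexahydrospiro[indene-1,2′-oxirane]-4-carboxylate (C7a′ formyl up; otherwise as in 18)
Conditions: MeI, CaCO3, MeCN–H2O (9:1), 45 °C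
Reagents that add atoms: water, O
Why: Alkylative hydrolysis of the dithioacetal (S-methylation, then hydrolysis) should unmask the aldehyde without touching epoxy sulfone, ester, alkyne or alkenes; C7a′ is now epimerisable, which step 10 exploits.

**Step 10**
Reactants: 21 aldehyde epoxy sulfone
Product: 23 bridged keto lactone aldehyde: target skeleton lacking ring B and the O2–C3 bond; C7a′ bears CHO (up) and C1′ (down); C3′ bears butanoyl (up) and O2′ (down); C3a′ bears but-3-enyl (down); C3a bears pent-1-ynyl; C7a bears CO2t-Bu, via C7a′ carboxylate 22 (not isolated)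
Conditions: CO2 (10 bar), DBU, Mg(OSO2CF3)2, MeCN, 40 °C
Reagents that add atoms: carbon dioxide, O=C=O
Why: Proposed new method: soft enolisation of the α-branched aldehyde (magnesium salt, amidine base) gives the C7a′ enolate, which adds reversibly to CO2; the β-oxo carboxylate then attacks C3′ of the Lewis-acid-activated epoxy sulfone, and the α-sulfonyl alkoxide at C8′ expels benzenesulfinate to unveil the butanoyl ketone. The closest known reaction types are the base-mediated, silver-catalysed carboxylative cyclisation of alkyne-tethered ketones with CO2 (C-carboxylation, then O-cyclisation of the β-keto carboxylate) and the opening of α,β-epoxy sulfones by nucleophiles at the β-carbon with loss of sulfinate to give α-substituted ketones. The lactone ring (O2′, C1′, C7a′, C3a′, C3′) closes 5-exo-tet and creates the 2-oxabicyclo[2.2.1]heptan-3-one; closure through the enolate oxygen itself is excluded because it would place a double bond at the C7a′ bridgehead. C7a′ is set dynamically: the aldehyde epimers interconvert through the enol, carboxylation is reversible, and only the carboxylate on the face of the C3a′ butenyl group should bridge, because the opposite bridge would force that butenyl group over the C6–C7 bond against the exo carbon of ring A. C3′ is set by the tether (O2′ must enter on the face of C1′): the epoxide epimer with its oxygen anti reacts with inversion, and the other should be funnelled through ionisation of the tertiary C3′–O bond, so all epoxy sulfone diastereomers are expected to converge. The step needs C- rather than O-carboxylation and attack at C3′ rather than C8′; the first is secured by the reversibility of O-carboxylation, the second by the five-membered transition state and the fully substituted, sulfonyl-deactivated C8′.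

**Step 11**
Reactants: 23 bridged keto lactone aldehyde
Product: 24 bridged keto lactone with C7a′ vinyl (up) in place of CHO; otherwise as 23
Conditions: Ph3PCH3Br, KN(SiMe3)2, THF, −78 → 0 °C
Reagents that add atoms: methyltriphenylphosphonium bromide, C[P+](c1ccccc1)(c1ccccc1)c1ccccc1.[Br-]
Why: Wittig methylenation should be chemoselective for the aldehyde over the hindered α-acyloxy ketone and the lactone; no stereocentre is affected.

**Step 12**
Reactants: 24 vinyl keto lactone tert-butyl ester
Product: 26 (Z)-butylidene butenolide diene: the target with ring B open (C7a′ vinyl up; C3a′ but-3-enyl down), via enynoic acid 25 (not isolated)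
Conditions: CF3CO2H, CH2Cl2, 0 → 23 °C; evaporate; AgNO3 (10 mol%), acetone, 23 °C, dark
Reagents that add atoms: none
Why: Acidolysis of the tert-butyl ester, then silver-catalysed 5-exo-dig cycloisomerisation of the (Z)-2-en-4-ynoic acid; anti addition of O and H across the alkyne should give the Z-butylidene lactone.

**Step 13**
Reactants: 26 (Z)-butylidene butenolide diene
Product: 27 target, CNP0423313.2
Conditions: second-generation Grubbs catalyst (5 mol%), CH2Cl2, 40 °C
Reagents that add atoms: none
Why: Ring-closing metathesis of the C7a′ vinyl and C3a′ butenyl groups should close ring B with the C6′=C7′ double bond and loss of ethene; the enol-lactone and tetrasubstituted alkenes are inert to the catalyst.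

**Compound list**

1 | (S)-4-(tert-butyldimethylsilyloxy)cyclopent-2-en-1-one | O=C1C=C[C@@H](O[Si](C)(C)C(C)(C)C)C1 | starting material
2 | 1,3-dithiane | C1CSCSC1 | starting material
3 | 4-iodobut-1-ene | C=CCCI | starting material
4 | 2-lithio-1,3-dithiane | [Li]C1SCCCS1 | intermediate
5 | lithium 4-(tert-butyldimethylsilyloxy)-3-(1,3-dithian-2-yl)cyclopent-1-en-1-olate (3,4-trans) | [Li]OC1=C[C@H](C2SCCCS2)[C@@H](O[Si](C)(C)C(C)(C)C)C1 | intermediate
6 | (2S,3S,4S)-2-(but-3-en-1-yl)-4-(tert-butyldimethylsilyloxy)-3-(1,3-dithian-2-yl)cyclopentan-1-one | O=C1C[C@H](O[Si](C)(C)C(C)(C)C)[C@@H](C2SCCCS2)[C@@H]1CCC=C | intermediate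
7 | (4R,5S)-5-(but-3-en-1-yl)-4-(1,3-dithian-2-yl)cyclopent-2-en-1-one | O=C1C=C[C@@H](C2SCCCS2)[C@@H]1CCC=C | intermediate
8 | 1-tert-butoxy-1-(tert-butyldimethylsilyloxy)ethene | C=C(OC(C)(C)C)O[Si](C)(C)C(C)(C)C | starting material
9 | tert-butyl 2-[4-(but-3-en-1-yl)-3-(tert-butyldimethylsilyloxy)-5-(1,3-dithian-2-yl)cyclopent-2-en-1-yl]acetate (1,5-trans; 4,5-trans) | CC(C)(C)[Si](C)(C)OC1=C[C@H](CC(=O)OC(C)(C)C)[C@@H](C2SCCCS2)[C@@H]1CCC=C | intermediate
10 | methyl acrylate | C=CC(=O)OC | starting material
11 | methyl 3-[3-(but-3-en-1-yl)-5-(2-tert-butoxy-2-oxoethyl)-4-(1,3-dithian-2-yl)-2-oxocyclopentyl]propanoate (all-trans) | O=C1[C@@H](CCC(=O)OC)[C@H](CC(=O)OC(C)(C)C)[C@@H](C2SCCCS2)[C@@H]1CCC=C | intermediate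
12 | chloromethyl phenyl sulfone | ClCS(=O)(=O)c1ccccc1 | starting material
13 | 1-iodopropane | CCCI | starting material
14 | (1-chlorobutyl) phenyl sulfone (racemic) | CCCC(Cl)S(=O)(=O)c1ccccc1 | intermediate
15 | (1-chloro-1-lithiobutyl) phenyl sulfone | CCCC([Li])(Cl)S(=O)(=O)c1ccccc1 | intermediate
16 | spiro epoxy sulfone diester (name as in step 6; epoxide carbons unassigned) | CCCC1(S(=O)(=O)c2ccccc2)OC13[C@@H](CCC(=O)OC)[C@H](CC(=O)OC(C)(C)C)[C@@H](C4SCCCS4)[C@@H]3CCC=C | intermediate
17 | lithium enolate of the ring-A tert-butyl β-keto ester (Dieckmann product of 16) | CCCC1(S(=O)(=O)c2ccccc2)OC13[C@H]2CCC(O[Li])=C(C(=O)OC(C)(C)C)[C@@H]2[C@@H](C4SCCCS4)[C@@H]3CCC=C | intermediate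
18 | enol triflate (name as in step 7) | CCCC1(S(=O)(=O)c2ccccc2)OC13[C@H]2CCC(OS(=O)(=O)C(F)(F)F)=C(C(=O)OC(C)(C)C)[C@@H]2[C@@H](C4SCCCS4)[C@@H]3CCC=C | intermediate
19 | pent-1-yne | CCCC#C | starting material
20 | enyne ester dithiane (name as in step 8) | CCCC1(S(=O)(=O)c2ccccc2)OC13[C@H]2CCC(C#CCCC)=C(C(=O)OC(C)(C)C)[C@@H]2[C@@H](C4SCCCS4)[C@@H]3CCC=C | intermediate
21 | aldehyde epoxy sulfone (name as in step 9) | CCCC1(S(=O)(=O)c2ccccc2)OC13[C@H]2CCC(C#CCCC)=C(C(=O)OC(C)(C)C)[C@@H]2[C@@H](C=O)[C@@H]3CCC=C | intermediate
22 | C7a′ carboxylate of 21 (CHO up; CO2− down), shown as its DBU-H+ salt | CCCC1(S(=O)(=O)c2ccccc2)OC13[C@H]2CCC(C#CCCC)=C(C(=O)OC(C)(C)C)[C@@H]2[C@](C=O)(C(=O)[O-])[C@@H]3CCC=C.C1CCC2=[NH+]CCCN2CC1 | intermediate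
23 | bridged keto lactone aldehyde (description as in step 10) | CCCC#CC1=C(C(=O)OC(C)(C)C)[C@@H]2[C@]3(C=O)C(=O)O[C@@](C(=O)CCC)([C@H]3CCC=C)[C@H]2CC1 | intermediate
24 | bridged keto lactone with C7a′ vinyl, tert-butyl ester | CCCC#CC1=C(C(=O)OC(C)(C)C)[C@@H]2[C@]3(C=C)C(=O)O[C@@](C(=O)CCC)([C@H]3CCC=C)[C@H]2CC1 | intermediate
25 | enynoic acid from 24 | CCCC#CC1=C(C(=O)O)[C@@H]2[C@]3(C=C)C(=O)O[C@@](C(=O)CCC)([C@H]3CCC=C)[C@H]2CC1 | intermediate
26 | (Z)-butylidene butenolide diene (target with ring B open) | CCC/C=C1\OC(=O)C2=C1CC[C@H]1[C@H]2[C@@]2(C=C)[C@H](CCC=C)[C@]1(C(=O)CCC)OC2=O | intermediate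
27 | CNP0423313.2 | CCC/C=C1\OC(=O)C2=C1CC[C@H]1[C@H]2[C@@]23C=CCC[C@@H]2[C@]1(C(=O)CCC)OC3=O | target

**Step count and risks**

Total step count: 13. Longest linear sequence: 12 steps (steps 1–4 and 6–13; step 5 is a one-step side branch).

Steps most likely to fail:

Step 10. Ring closure onto the fully substituted C3′ may be too slow, all the more because bridging forces the C6–C7 bond of the trans-fused ring A towards an eclipsed geometry. Decarboxylation back to the aldehyde, aldol self-condensation, or Lewis-acid rearrangement of the epoxy sulfone could then take over. The epoxide epimer that needs ionisation may also fail to converge. The fallback uses known chemistry, sets out from 21 and returns at 23. Condensation with pyrrolidine should give the pyrrolidine enamine F1. Enamine C-acylation with 2-(trimethylsilyl)ethyl chloroformate and aqueous hydrolysis should give the α-formyl 2-(trimethylsilyl)ethyl ester F2 as both C7a′ epimers. Fluoride cleavage of the silylethyl ester then frees the carboxylate, which should open the epoxy sulfone in the presence of Mg(OSO2CF3)2 to give 23. The epimer that cannot bridge should lose CO2 and regenerate 21 for recycling.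

Step 1. C-alkylation of the lithium enolate by the unactivated primary iodide may be slow. Proton transfer between enolate and product (loss of regiocontrol, polyalkylation) and β-elimination of silanolate could then compete. The fallback sets out from 1 and returns at 6. α-Iodination of the enone (I2, pyridine) should give the 2-iodo enone F3. Negishi coupling with but-3-enylzinc bromide (PdCl2(dppf)) should give the 2-butenyl enone F4. Conjugate addition of 2-lithio-1,3-dithiane (HMPA), anti to the silyloxy group, and protonation to the 2,3-trans ketone then returns 6.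

Step 6. The bulky α-chloro sulfonyl carbanion may deprotonate the hindered, enolisable 2,5-disubstituted cyclopentanone instead of adding to it. The intermediate alkoxide may also acylate onto the neighbouring methyl ester before it closes the epoxide. The fallback sets out from 11 and returns at 16. Addition of the smaller lithiated butyl phenyl sulfone in the presence of CeCl3 should give the β-hydroxy sulfone F5. Dehydration with the Burgess reagent should give the vinyl sulfone F6. Nucleophilic epoxidation (t-BuOOH, n-BuLi, THF) then gives 16.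

**Further compounds**

F1 | step 10 | pyrrolidine enamine of 21 (C7a′=C7′H–N) | CCCC1(S(=O)(=O)c2ccccc2)OC13[C@H]2CCC(C#CCCC)=C(C(=O)OC(C)(C)C)[C@@H]2C(=CN4CCCC4)[C@@H]3CCC=C
F2 | step 10 | α-formyl 2-(trimethylsilyl)ethyl ester at C7a′ (both epimers) | CCCC1(S(=O)(=O)c2ccccc2)OC13[C@H]2CCC(C#CCCC)=C(C(=O)OC(C)(C)C)[C@@H]2C(C=O)(C(=O)OCC[Si](C)(C)C)[C@@H]3CCC=C
F3 | step 1 | (S)-4-(tert-butyldimethylsilyloxy)-2-iodocyclopent-2-en-1-one | O=C1C(I)=C[C@@H](O[Si](C)(C)C(C)(C)C)C1
F4 | step 1 | (S)-2-(but-3-en-1-yl)-4-(tert-butyldimethylsilyloxy)cyclopent-2-en-1-one | O=C1C(CCC=C)=C[C@@H](O[Si](C)(C)C(C)(C)C)C1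
F5 | step 6 | β-hydroxy sulfone from 11 (C3′–OH; C8′–SO2Ph) | CCCC(S(=O)(=O)c1ccccc1)C1(O)[C@@H](CCC(=O)OC)[C@H](CC(=O)OC(C)(C)C)[C@@H](C2SCCCS2)[C@@H]1CCC=C
F6 | step 6 | vinyl sulfone (C3′=C8′) | CCCC(S(=O)(=O)c1ccccc1)=C1[C@@H](CCC(=O)OC)[C@H](CC(=O)OC(C)(C)C)[C@@H](C2SCCCS2)[C@@H]1CCC=C
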